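Slowness was what I read first: the north run had used 37.5% of its starting material by 40.0 h, and along a nearly straight line.

the same everywhere: gas 4.8 mM (held)

| run | starting material | free catalyst | remark | time |
|---|---|---|---|---|
| south-east | 0.050 M | 14 µM | run made earlier |  |
| north | 0.050 M | 22 µM | run made earlier |  |
| west | 0.025 M | 29 µM | run made earlier |  |
| eta | 0.050 M | 29 µM |  | 40 h |
| zeta | 0.050 M | 29 µM |  | 60 h |
| beta | 0.050 M | 29 µM |  | 90 h |

| run | time / h | over-reaction product / % | starting material / % | target / % | catalyst intermediate C / % |
|---|---|---|---|---|---|
| south-east | 3.00 | 0 | 98.8 | 1.9 | 0 |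
| south-east | 6.00 | 0 | 97.8 | 2.7 | 0.2 |
| south-east | 12.0 | 2.3 | 91.7 | 6.2 | 0 |
| south-east | 20.0 | 1.0 | 87.6 | 8.4 | 0.3 |
| south-east | 40.0 | 9.5 | 74.4 | 16.7 | 1.4 |
| north | 4.00 | 0.8 | 96.8 | 4.0 | 0.2 |
| north | 10.0 | 1.4 | 91.3 | 9.5 | 0 |
| north | 20.0 | 4.0 | 79.8 | 15.9 | 0.2 |
| north | 30.0 | 6.1 | 72.8 | 23.4 | 1.3 |
| north | 40.0 | 10.5 | 62.5 | 28.7 | 0 |
| west | 3.00 | 1.1 | 95.8 | 7.6 | 0 |
| west | 6.00 | 0 | 85.2 | 11.3 | 0.4 |
| west | 12.0 | 2.4 | 74.4 | 24.1 | 0 |
| west | 20.0 | 5.7 | 56.7 | 34.9 | 0 |
| west | 40.0 | 22.1 | 24.8 | 52.9 | 0.4 |

(standard deviation of a reading: 1 percentage point)

- the analysis behind the earlier runs scatters by 1 percentage point, standard deviation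
- at the start none of the gas is in solution

- which of these there is most of at the end, counted by the starting material in it, eta (starting material / catalyst intermediate C / over-reaction product / target)
- which of these there is most of at the end, counted by the starting material in it, zeta (starting material / catalyst intermediate C / over-reaction product / target)
- which of these there is most of at the end, counted by the starting material in it, beta (starting material / catalyst intermediate C / over-reaction product / target)
- how much there is at the end of the one of these that leads, in percent of the starting material charged: eta
- how much there is at the end of the one of these that leads, in percent of the starting material charged: zeta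
- how much there is at the end of the one of these that leads, in percent of the starting material charged: beta

I divided what the north run used by its catalyst and its time, and got a turnover frequency of 21.3 h⁻¹. The south-east run gave 22.9 h⁻¹ by the same reckoning. From this I made the clearing time, the hours a flask would need to pass its whole charge through its catalyst at the north run's turnover. For eta, zeta and beta it came to 80.9 h.

Then I ran the flask slowly in my head. At the start none of the gas was in solution, yet target stood in the first reading of the north run: by 4.00 h it read 4.0% of target and 0.8% of over-reaction product. Catalyst intermediate C stayed out of the contest, since the catalyst charged in eta, zeta and beta is 0.0580% of the starting material, far less than the charge. In the middle, over-reaction product climbed, and it seemed to follow the hours: at 40.0 h the west run's 22.1%, counted on the larger charge, was 11.1%, beside 10.5% in the north run and 9.5% in the south-east run.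

The end showed a sag. The west run's clearing time was 40.5 h, so its last reading stood at 0.988 clearing times, yet a quarter of its starting material remained. My straight line left 50.6% in eta and 25.9% in zeta, and I expected the sag to raise both. Beta, at 90 h, runs past its clearing time, so I put its remainder near or below the west run's quarter.

My reckoning stopped at the starting material, while the forecast went on to name leaders: starting material at 51% in eta, target at 44% in zeta, and over-reaction product at 54% in beta. Of over-reaction product it wrote “so it lags and then accelerates”.

The simulation gave starting material at 54.2% in eta, target at 45.3% in zeta and target at 46.6% in beta, where over-reaction product stood at 38.2%, so the forecast's third leader was wrong.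

    catalyst intermediate A ⇌ catalyst intermediate B (K = 0.310, k = 100 h⁻¹)
    catalyst intermediate C ⇌ catalyst intermediate D (K = 0.180, k = 5400 h⁻¹)
    starting material + free catalyst → catalyst intermediate A (k = 5300 M⁻¹ h⁻¹)
    reagent + target → over-reaction product (k = 13.0 M⁻¹ h⁻¹)
    reagent + catalyst intermediate B → catalyst intermediate C (k = 7.50 × 10⁵ M⁻¹ h⁻¹)
    catalyst intermediate D ⇌ free catalyst + target (K = 0.0850 M, k = 270 h⁻¹)
    gas ⇌ reagent, rate k7*(csat - [reagent]) (kL = 0.180 h⁻¹)

Beta ran 1.11 clearing times and kept 15% of its starting material. The neighbour of beta charged with 4.9 × 10⁻⁵ M of free catalyst had a clearing time of 47.9 h, so its 90 h were 1.88 clearing times. That neighbour kept 3.42% of its starting material and held 58.7% of target and 37.8% of over-reaction product, beside 38.2% in beta.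

The numbers in the tables are calculated with constants of no real substance.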